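**Plan**

- Locants are those of the target as a 5,6,7,8-tetrahydronaphthalene-2-carboxylic acid: C2 CO2H, C3/C4 OH, C5 CHMe, C8 CH bearing the side chain C1'–C7'.
- Retrosynthesis: (i) three O-benzyl groups off; (ii) ring bond C4a–C5 cut to an aryl bromide (Br on C4a) and a terminal olefin (C5=CH2, the CH2 being the future methyl); (iii) C5–C6 cut (vinyl bromide as the C5/methyl unit); (iv) C8–C2' cut to an aryl vinyl carbinol and the aldehyde of the C1'–C7' chain.
- Forward: the fully substituted benzoate ring is made first, the chain is joined to it by iridium/amine dual catalysis and lengthened by two carbons, and the carbocycle is closed last by cobalt-hydride/nickel hydroarylation.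
- What makes the closure possible: C4a lies between the C4 oxygen and the chain-bearing C8a, which in the aldehyde precursor is the isovanillin position (between a free OH and CHO) and so can be marked with bromine; C5 is the internal carbon of a monosubstituted olefin four carbons from C8a, so Markovnikov hydrogen-atom transfer puts a radical exactly there.
- Stereochemistry: C6' from (S)-3-bromo-2-methylpropan-1-ol; C8 and C2' from the two catalysts of the allylation; C5 from the ring closure, trans to the C8 substituent because both groups sit pseudoaxial (peri strain with O4 and H1).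

Key step: step 13

Assumption: in step 9 each catalyst fixes one centre independently (ligand: C8; amine: C2'). (R)-L and the (R)-prolinol ether are taken as the pair that gives 14; the antipode of either catalyst is used if its facial sense is the opposite.

**Route**

Step 1
Reactants: 1 4-hydroxy-3-iodo-5-methoxybenzaldehyde (5-iodovanillin)
Product: 2 5-formyl-2-hydroxy-3-methoxybenzoic acid
Conditions: Pd(OAc)2 (cat.), dppf, CO (1 atm), K2CO3, DMF/H2O, 80 °C; then aq. HCl
Reagents that add atoms: carbon monoxide [C-]#[O+]; water O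
Why: Palladium-catalysed hydroxycarbonylation of the aryl iodide (oxidative addition of zerovalent palladium, CO insertion, hydrolysis of the acylpalladium) should put the future C2 carboxyl next to the free phenol while the aldehyde stays inert.

Step 2
Reactants: 2 5-formyl-2-hydroxy-3-methoxybenzoic acid
Product: 3 5-formyl-2,3-dihydroxybenzoic acid
Conditions: BBr3, CH2Cl2, −78 °C → rt; then H2O
Reagents that add atoms: none
Why: Lewis-acid cleavage of the aryl methyl ether (borane adduct, bromide attack on the methyl group) should free the 3-hydroxyl, which is needed to steer the next halogenation.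

Step 3
Reactants: 3 5-formyl-2,3-dihydroxybenzoic acid
Product: 4 4-bromo-5-formyl-2,3-dihydroxybenzoic acid
Conditions: Br2 (1 equiv), NaOAc, AcOH, rt
Reagents that add atoms: bromine BrBr
Why: Electrophilic aromatic bromination should go to position 4 of 3 (the future C4a), between the free 3-hydroxyl and the formyl group, as isovanillin gives 2-bromoisovanillin; the only other free position is wedged between CHO and CO2H, and all ortho/para positions of the 2-hydroxyl are substituted.

Step 4
Reactants: 4 4-bromo-5-formyl-2,3-dihydroxybenzoic acid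
Product: 5 benzyl 2,3-bis(benzyloxy)-4-bromo-5-formylbenzoate
Conditions: BnBr (3.5 equiv), K2CO3, DMF, 60 °C
Reagents that add atoms: benzyl bromide BrCc1ccccc1
Why: Williamson O-alkylation of both phenols and of the carboxylate should install one kind of protecting group that hydrogenolysis removes at the end without touching acetates.

Step 5
Reactants: 5 benzyl 2,3-bis(benzyloxy)-4-bromo-5-formylbenzoate
Product: 6 benzyl 2,3-bis(benzyloxy)-4-bromo-5-(1-hydroxyprop-2-en-1-yl)benzoate (racemic)
Conditions: vinylmagnesium bromide, THF, −78 °C; aq. NH4Cl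
Reagents that add atoms: vinylmagnesium bromide C=C[Mg]Br
Why: Grignard 1,2-addition should take place at the aldehyde, which at −78 °C is far more electrophilic than the hindered benzyl benzoate; the carbinol centre is left racemic on purpose because step 9 is enantioconvergent.

Step 6
Reactants: 7 2-(3-chloropropyl)-1,3-dioxolane; 8 (2S)-3-bromo-2-methylpropan-1-ol
Product: 11 (2R)-6-(1,3-dioxolan-2-yl)-2-methylhexan-1-ol, via Grignard reagent 9 (not isolated), via magnesium alkoxide 10 (not isolated)
Conditions: 7, Mg, THF, 60 °C (gives 9); 8, MeMgCl (1 equiv), THF, −20 °C (gives 10); combine, Li2CuCl4 (cat.), −20 → 0 °C; aq. NH4Cl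
Reagents that add atoms: none
Why: Copper-catalysed sp3–sp3 Grignard cross-coupling at the primary bromide should leave the stereocentre untouched, since it is one carbon away from the reacting CH2 (the descriptor changes from S to R only through the priority rules), with the alcohol masked as its magnesium alkoxide.

Step 7
Reactants: 11 (2R)-6-(1,3-dioxolan-2-yl)-2-methylhexan-1-ol
Product: 12 (2R)-6-(1,3-dioxolan-2-yl)-2-methylhexyl acetate
Conditions: Ac2O, pyridine, DMAP (cat.), CH2Cl2, 0 °C → rt
Reagents that add atoms: acetic anhydride CC(=O)OC(C)=O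
Why: DMAP-catalysed acetylation should install the C7' acetate of the target at the outset, so this oxygen needs no separate protecting group.

Step 8
Reactants: 12 (2R)-6-(1,3-dioxolan-2-yl)-2-methylhexyl acetate
Product: 13 (2R)-2-methyl-7-oxoheptyl acetate
Conditions: 1 M aq. HCl, THF, rt
Reagents that add atoms: water O
Why: Acid-catalysed acetal hydrolysis should release the aldehyde, a primary acetate being stable to dilute aqueous acid at room temperature.

Step 9
Reactants: 6 racemic aryl vinyl carbinol; 13 (2R)-2-methyl-7-oxoheptyl acetate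
Product: 14 benzyl 5-[(3S,4S,8R)-9-acetoxy-4-formyl-8-methylnon-1-en-3-yl]-2,3-bis(benzyloxy)-4-bromobenzoate
Conditions: [Ir(cod)Cl]2 (cat.), (R)-L [(R)-BINOL-derived N-dibenzo[b,f]azepinyl phosphoramidite–olefin ligand] (cat.), (R)-2-{bis[3,5-bis(trifluoromethyl)phenyl](trimethylsilyloxy)methyl}pyrrolidine (cat.), (MeO)2P(O)OH (promoter), 1,2-dichloroethane, 25 °C
Reagents that add atoms: none
Why: In this stereodivergent dual iridium/amine-catalysed α-allylation of a linear aldehyde, the iridium complex should ionise both enantiomers of 6 to one π-allyl species and fix the benzylic centre (future C8), while the diarylprolinol silyl ether enamine of 13 fixes the α-centre (future C2'), each catalyst acting independently and the remote C6' centre having no say.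

Step 10
Reactants: 14 γ,δ-unsaturated aldehyde
Product: 15 benzyl 5-[(3S,4S,8R)-9-acetoxy-4-(hydroxymethyl)-8-methylnon-1-en-3-yl]-2,3-bis(benzyloxy)-4-bromobenzoate
Conditions: NaBH4, MeOH/CH2Cl2, −40 °C
Reagents that add atoms: none
Why: Chemoselective borohydride reduction of the aldehyde at low temperature, before the α-centre can epimerise, should leave the acetate, the benzyl ester and the aryl bromide untouched.

Step 11
Reactants: 15 primary alcohol
Product: 16 benzyl 5-[(3S,4S,8R)-9-acetoxy-4-(acetoxymethyl)-8-methylnon-1-en-3-yl]-2,3-bis(benzyloxy)-4-bromobenzoate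
Conditions: Ac2O, pyridine, DMAP (cat.), CH2Cl2, 0 °C → rt
Reagents that add atoms: acetic anhydride CC(=O)OC(C)=O
Why: Acetylation of the new primary alcohol should complete the diacetate of the target, both acetates being stable to all later steps.

Step 12
Reactants: 16 vinyl diacetate
Product: 18 benzyl 5-[(5S,6S,10R)-11-acetoxy-6-(acetoxymethyl)-10-methylundec-1-en-5-yl]-2,3-bis(benzyloxy)-4-bromobenzoate, via B-alkyl-9-BBN adduct 17 (not isolated)
Conditions: 9-BBN, THF, 0 °C → rt; then Pd(dppf)Cl2 (cat.), AsPh3, vinyl bromide (excess), aq. K3PO4, DMF, rt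
Reagents that add atoms: vinyl bromide C=CBr
Why: Anti-Markovnikov hydroboration of the vinyl group followed by B-alkyl Suzuki–Miyaura coupling should lengthen the chain to the but-3-enyl group, the unhindered vinyl bromide in excess undergoing oxidative addition much faster than the di-ortho-substituted aryl bromide that is kept for step 13.

Step 13
Reactants: 18 aryl bromide with but-3-enyl chain
Product: 19 benzyl (5R,8S)-3,4-bis(benzyloxy)-8-[(2S,6R)-1,7-diacetoxy-6-methylheptan-2-yl]-5-methyl-5,6,7,8-tetrahydronaphthalene-2-carboxylate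
Conditions: NiBr2·diglyme (cat.), 4,4'-di-tert-butyl-2,2'-bipyridine, Co(salen) (cat., divalent cobalt; salen = N,N'-bis(3,5-di-tert-butylsalicylidene)ethylenediamine dianion), N-fluoro-2,4,6-trimethylpyridinium tetrafluoroborate (substoichiometric, initiator), PhSiH2(Oi-Pr), DMPU, rt, high dilution
Reagents that add atoms: none
Why: Proposed new method: a cobalt salen hydride (trivalent cobalt) should transfer a hydrogen atom to the terminal CH2 of the olefin, the secondary C5 radical should be captured by the aryl–nickel bromide formed by oxidative addition of zerovalent nickel into the C4a–Br bond, and C–C reductive elimination from the aryl(alkyl)nickel species (trivalent nickel) should close the C4a–C5 bond, after which monovalent nickel and divalent cobalt exchange an electron to restart both cycles, so the silane is the only stoichiometric reagent. The closest known reaction type is the intermolecular cobalt/nickel dual-catalysed branch-selective hydroarylation of terminal olefins with haloarenes, which has not been run as a ring closure. The carbocycle closes in a 6-exo-trig sense with respect to the olefin, through a seven-membered nickelacycle that contracts on reductive elimination. C5 is the only new stereocentre: capture of the planar radical by nickel is reversible, so the outcome is decided in tetralin-like half-chair transition states of the reductive elimination, in which the C5 methyl turns pseudoaxial to avoid the C4 benzyloxy group and the C8 side chain turns pseudoaxial to avoid H1, and 5,8-diaxial is the trans (5R,8S) arrangement. Site selectivity (C4a against C1, both ortho to the chain) is secured by the bromine on C4a, Markovnikov selectivity by the hydrogen-atom-transfer step, and chemoselectivity by the neutral conditions that leave the benzyl ester, benzyl ethers and acetates alone.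

Step 14
Reactants: 19 tribenzyl-protected tetralin
Product: 20 (5R,8S)-8-[(2S,6R)-1,7-diacetoxy-6-methylheptan-2-yl]-3,4-dihydroxy-5-methyl-5,6,7,8-tetrahydronaphthalene-2-carboxylic acid (CNP0245723.1)
Conditions: H2 (1 atm), Pd/C, EtOAc, rt
Reagents that add atoms: none
Why: Hydrogenolysis should remove the two benzyl ethers and the benzyl ester in one operation without affecting the acetates, the tetralin or its stereocentres.

**Compound list**

1 | 4-hydroxy-3-iodo-5-methoxybenzaldehyde (5-iodovanillin) | COc1cc(C=O)cc(I)c1O | starting material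
2 | 5-formyl-2-hydroxy-3-methoxybenzoic acid | COc1cc(C=O)cc(C(=O)O)c1O | intermediate
3 | 5-formyl-2,3-dihydroxybenzoic acid | O=Cc1cc(O)c(O)c(C(=O)O)c1 | intermediate
4 | 4-bromo-5-formyl-2,3-dihydroxybenzoic acid | O=Cc1cc(C(=O)O)c(O)c(O)c1Br | intermediate
5 | benzyl 2,3-bis(benzyloxy)-4-bromo-5-formylbenzoate | O=Cc1cc(C(=O)OCc2ccccc2)c(OCc2ccccc2)c(OCc2ccccc2)c1Br | intermediate
6 | benzyl 2,3-bis(benzyloxy)-4-bromo-5-(1-hydroxyprop-2-en-1-yl)benzoate (racemic) | C=CC(O)c1cc(C(=O)OCc2ccccc2)c(OCc2ccccc2)c(OCc2ccccc2)c1Br | intermediate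
7 | 2-(3-chloropropyl)-1,3-dioxolane | ClCCCC1OCCO1 | starting material
8 | (2S)-3-bromo-2-methylpropan-1-ol | OC[C@H](C)CBr | starting material
9 | [3-(1,3-dioxolan-2-yl)propyl]magnesium chloride | Cl[Mg]CCCC1OCCO1 | intermediate
10 | chloromagnesium (2S)-3-bromo-2-methylpropan-1-olate | Cl[Mg]OC[C@H](C)CBr | intermediate
11 | (2R)-6-(1,3-dioxolan-2-yl)-2-methylhexan-1-ol | OC[C@H](C)CCCCC1OCCO1 | intermediate
12 | (2R)-6-(1,3-dioxolan-2-yl)-2-methylhexyl acetate | CC(=O)OC[C@H](C)CCCCC1OCCO1 | intermediate
13 | (2R)-2-methyl-7-oxoheptyl acetate | CC(=O)OC[C@H](C)CCCCC=O | intermediate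
14 | benzyl 5-[(3S,4S,8R)-9-acetoxy-4-formyl-8-methylnon-1-en-3-yl]-2,3-bis(benzyloxy)-4-bromobenzoate | CC(=O)OC[C@H](C)CCC[C@H](C=O)[C@@H](c1cc(C(=O)OCc2ccccc2)c(OCc2ccccc2)c(OCc2ccccc2)c1Br)C=C | intermediate
15 | benzyl 5-[(3S,4S,8R)-9-acetoxy-4-(hydroxymethyl)-8-methylnon-1-en-3-yl]-2,3-bis(benzyloxy)-4-bromobenzoate | CC(=O)OC[C@H](C)CCC[C@H](CO)[C@@H](c1cc(C(=O)OCc2ccccc2)c(OCc2ccccc2)c(OCc2ccccc2)c1Br)C=C | intermediate
16 | benzyl 5-[(3S,4S,8R)-9-acetoxy-4-(acetoxymethyl)-8-methylnon-1-en-3-yl]-2,3-bis(benzyloxy)-4-bromobenzoate | CC(=O)OC[C@H](C)CCC[C@H](COC(C)=O)[C@@H](c1cc(C(=O)OCc2ccccc2)c(OCc2ccccc2)c(OCc2ccccc2)c1Br)C=C | intermediate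
17 | benzyl 5-[(3S,4S,8R)-9-acetoxy-4-(acetoxymethyl)-1-(9-borabicyclo[3.3.1]nonan-9-yl)-8-methylnonan-3-yl]-2,3-bis(benzyloxy)-4-bromobenzoate | CC(=O)OC[C@H](C)CCC[C@H](COC(C)=O)[C@@H](c1cc(C(=O)OCc2ccccc2)c(OCc2ccccc2)c(OCc2ccccc2)c1Br)CCB1C2CCCC1CCC2 | intermediate
18 | benzyl 5-[(5S,6S,10R)-11-acetoxy-6-(acetoxymethyl)-10-methylundec-1-en-5-yl]-2,3-bis(benzyloxy)-4-bromobenzoate | CC(=O)OC[C@H](C)CCC[C@H](COC(C)=O)[C@@H](c1cc(C(=O)OCc2ccccc2)c(OCc2ccccc2)c(OCc2ccccc2)c1Br)CCC=C | intermediate
19 | benzyl (5R,8S)-3,4-bis(benzyloxy)-8-[(2S,6R)-1,7-diacetoxy-6-methylheptan-2-yl]-5-methyl-5,6,7,8-tetrahydronaphthalene-2-carboxylate | CC(=O)OC[C@H](C)CCC[C@H](COC(C)=O)[C@@H]1CC[C@@H](C)c2c1cc(C(=O)OCc3ccccc3)c(OCc3ccccc3)c2OCc3ccccc3 | intermediate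
20 | (5R,8S)-8-[(2S,6R)-1,7-diacetoxy-6-methylheptan-2-yl]-3,4-dihydroxy-5-methyl-5,6,7,8-tetrahydronaphthalene-2-carboxylic acid (CNP0245723.1) | CC(=O)OC[C@H](C)CCC[C@H](COC(C)=O)[C@@H]1CC[C@@H](C)c2c1cc(C(=O)O)c(O)c2O | target

**Count**

Total steps: 14. Longest linear sequence: 11 steps (steps 1–5 and 9–14); the side-chain aldehyde 13 takes 3 steps (6–8).

**Steps most likely to fail**

Step 13 (proposed new method). What may go wrong: capture of the C5 radical by the aryl–nickel species may be slow or unselective, so that reduction of the C–Br bond, hydrogenation or isomerisation of the olefin take over; facial selectivity at C5 may be insufficient. Fallback with known chemistry, from 18 back to 19: an intramolecular Mizoroki–Heck reaction (Pd(OAc)2, PPh3, Et3N, MeCN, 80 °C; 6-exo carbopalladation, β-hydride elimination, migration of the exocyclic double bond into the ring) would give benzyl (8S)-3,4-bis(benzyloxy)-8-[(2S,6R)-1,7-diacetoxy-6-methylheptan-2-yl]-5-methyl-7,8-dihydronaphthalene-2-carboxylate F1. Hydrogenation of this trisubstituted aryl olefin with a chiral iridium phosphine–oxazoline catalyst ([Ir(cod)(PHOX)]BArF, monovalent iridium; H2 50 bar, CH2Cl2), with the ligand enantiomer that adds hydrogen to the face giving 5R and so overrides the C8 substituent, would return to 19.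

Step 12. What may go wrong: zerovalent palladium may insert into the aryl bromide in competition with vinyl bromide (cyclised or reduced by-products), and the aqueous base may hydrolyse an acetate. Fallback, from 16 back to 18: linear-selective hydroformylation (Rh(acac)(CO)2, Xantphos, CO/H2, toluene, 70 °C) would give benzyl 5-[(4S,5S,9R)-10-acetoxy-5-(acetoxymethyl)-9-methyl-1-oxodecan-4-yl]-2,3-bis(benzyloxy)-4-bromobenzoate F2. Wittig methylenation (Ph3P=CH2 from Ph3PCH3Br and KHMDS, THF, −78 → 0 °C) would return to 18; no zerovalent palladium meets the aryl bromide on this path.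

Step 3. What may go wrong: bromine may enter para to the directing hydroxyl or attack ipso to the carboxyl group with loss of CO2. Fallback, from 1 back to 5, in which the carboxyl is introduced only after the halogenation:
- demethylation (AlCl3, pyridine, CH2Cl2, reflux) would give 3,4-dihydroxy-5-iodobenzaldehyde F3;
- bromination (Br2, NaOAc, AcOH), now with the site para to the directing hydroxyl flanked by CHO and I, would give 2-bromo-3,4-dihydroxy-5-iodobenzaldehyde F4;
- benzylation (BnBr, K2CO3, DMF) would give 3,4-bis(benzyloxy)-2-bromo-5-iodobenzaldehyde F5;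
- iodide-selective benzyloxycarbonylation (PdCl2(PPh3)2, CO, BnOH, Et3N, 70 °C) would return to 5.

Further compounds
F1 | step 13 | benzyl (8S)-3,4-bis(benzyloxy)-8-[(2S,6R)-1,7-diacetoxy-6-methylheptan-2-yl]-5-methyl-7,8-dihydronaphthalene-2-carboxylate | CC(=O)OC[C@H](C)CCC[C@H](COC(C)=O)[C@@H]1CC=C(C)c2c1cc(C(=O)OCc3ccccc3)c(OCc3ccccc3)c2OCc3ccccc3
F2 | step 12 | benzyl 5-[(4S,5S,9R)-10-acetoxy-5-(acetoxymethyl)-9-methyl-1-oxodecan-4-yl]-2,3-bis(benzyloxy)-4-bromobenzoate | CC(=O)OC[C@H](C)CCC[C@H](COC(C)=O)[C@@H](c1cc(C(=O)OCc2ccccc2)c(OCc2ccccc2)c(OCc2ccccc2)c1Br)CCC=O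
F3 | step 3 | 3,4-dihydroxy-5-iodobenzaldehyde | O=Cc1cc(O)c(O)c(I)c1
F4 | step 3 | 2-bromo-3,4-dihydroxy-5-iodobenzaldehyde | O=Cc1cc(I)c(O)c(O)c1Br
F5 | step 3 | 3,4-bis(benzyloxy)-2-bromo-5-iodobenzaldehyde | O=Cc1cc(I)c(OCc2ccccc2)c(OCc2ccccc2)c1Br
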